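**Assumption:** positions are given in germacrane numbering (lactone O on C6, angelates on C8 and C9, CO2H = C14 on C10, lactone C=O = C12, exo-methylene = C13, ring methyl = C15); the target SMILES is read as 6R,7S,8S,9S with ring-cis C1=C10 and C4=C5; lithium, sodium, indium and zinc derivatives of numbered compounds are treated as reagent forms and are not numbered.

## Retrosynthetic overview

1. 23 ⇒ 21: the last bond made is C6–O, by acid-catalysed 1,4-hydrolactonisation of a macrocyclic exo-methylene 1,3-diene; it closes the γ-lactone, sets C6 and the 4Z olefin, and frees the C14 acid.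
2. 21 ⇒ 20 ⇒ 17: the ten-membered carbocycle is closed by ring-closing metathesis (C5=C6) after both angelate C–O bonds are made on diol 17 with two equivalents of angelic acid.
3. 17 ⇒ 12 + 16: C7–C8 by indium Barbier allylation of an α-hydroxy aldehyde with a dienyl bromide (sets C7 and C8).
4. 12 ⇒ 9 ⇒ 8 + 5: C9–O by Evans/Davis enolate hydroxylation of an alkylidene succinate made by Horner–Wadsworth–Emmons olefination of myrcene-derived aldehyde 8.
5. Ring order: ten-membered ring first (step 12), γ-lactone last (step 13).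

## Route

Step 1
Reactants: 1 (4S)-4-benzyl-1,3-oxazolidin-2-one; 2 bromoacetyl bromide
Product: 3 (4S)-4-benzyl-3-(bromoacetyl)-1,3-oxazolidin-2-one
Conditions: n-BuLi, THF, −78 °C; then 2, −78 → 0 °C
Reagents that add atoms: none
Why: N-acylation of the lithiated Evans oxazolidinone by the acid bromide is fast at −78 °C and does not touch the C4 stereocentre.

Step 2
Reactants: 4 tert-butyl (diethoxyphosphoryl)acetate; 3 (4S)-4-benzyl-3-(bromoacetyl)-1,3-oxazolidin-2-one
Product: 5 tert-butyl 4-[(4S)-4-benzyl-2-oxo-1,3-oxazolidin-3-yl]-2-(diethoxyphosphoryl)-4-oxobutanoate (both C2 epimers)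
Conditions: NaH, THF, 0 °C; then 3, 0 → 23 °C
Reagents that add atoms: none
Why: SN2 alkylation of the sodium phosphonoacetate with the reactive α-bromo imide gives the phosphonosuccinate-type Horner–Wadsworth–Emmons reagent; the new CH(P) centre is irrelevant because it becomes sp2 in step 4.

Step 3
Reactants: 6 myrcene
Product: 8 4-methylidenehex-5-enal, via ozonide 7 (not isolated)
Conditions: O3 (1.0 equiv, Sudan Red 7B end-point), CH2Cl2, −78 °C; then Me2S, −78 → 23 °C
Reagents that add atoms: ozone, [O-][O+]=O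
Why: Chemoselective ozonolysis, because the electron-rich trisubstituted olefin reacts with ozone faster than the conjugated diene, and reductive cleavage of the ozonide gives the aldehyde.

Step 4
Reactants: 8 4-methylidenehex-5-enal; 5 phosphonate imide
Product: 9 tert-butyl (2E)-2-{2-[(4S)-4-benzyl-2-oxo-1,3-oxazolidin-3-yl]-2-oxoethyl}-6-methylideneocta-2,7-dienoate
Conditions: LiCl, DBU, MeCN, 0 → 23 °C
Reagents that add atoms: none
Why: Masamune–Roush Horner–Wadsworth–Emmons olefination of an α-substituted phosphonoacetate gives the (E)-trisubstituted enoate (chain trans to CO2t-Bu, cis to the future C9), which is the ring-cis C1=C10 geometry of the target, under conditions mild enough for the imide.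

Step 5
Reactants: 9 alkylidene succinate imide
Product: 10 tert-butyl (2E)-2-{(1S)-2-[(4S)-4-benzyl-2-oxo-1,3-oxazolidin-3-yl]-1-hydroxy-2-oxoethyl}-6-methylideneocta-2,7-dienoate
Conditions: NaN(SiMe3)2, THF, −78 °C; then 2-(phenylsulfonyl)-3-phenyloxaziridine, −78 °C; AcOH quench
Reagents that add atoms: 2-(phenylsulfonyl)-3-phenyloxaziridine, O=S(=O)(c1ccccc1)N1OC1c1ccccc1
Why: Evans asymmetric enolate hydroxylation with the Davis oxaziridine: the chelated (Z)-sodium dienolate is oxidised at its α-carbon on the face opposite the benzyl group (same sense as Evans alkylation), which sets C9 as S.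

Step 6
Reactants: 10 α-hydroxy imide
Product: 11 tert-butyl (2E)-2-[(1S)-1,2-dihydroxyethyl]-6-methylideneocta-2,7-dienoate
Conditions: LiBH4, H2O (1 equiv), THF/Et2O, 0 °C
Reagents that add atoms: none
Why: Reductive removal of the auxiliary: LiBH4 reduces the activated imide carbonyl while the hindered conjugated tert-butyl ester survives, and C9 is not touched.

Step 7
Reactants: 11 diol
Product: 12 tert-butyl (2E)-2-[(1S)-1-hydroxy-2-oxoethyl]-6-methylideneocta-2,7-dienoate
Conditions: TEMPO (10 mol%), PhI(OAc)2, CH2Cl2, 0 → 23 °C; used crude at once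
Reagents that add atoms: none
Why: Oxoammonium (TEMPO) oxidation is selective for the primary over the secondary hydroxyl and runs without base, so the configurationally labile α-hydroxy aldehyde is not epimerised.

Step 8
Reactants: 13 tert-butyl acrylate; 14 acrolein
Product: 15 tert-butyl 3-hydroxy-2-methylidenepent-4-enoate (racemic)
Conditions: DABCO (20 mol%), 1,4-dioxane/H2O (1:1), 23 °C, 3 d
Reagents that add atoms: none
Why: Morita–Baylis–Hillman reaction, in which the DABCO–acrylate zwitterion adds 1,2 to the aldehyde carbon of acrolein; the carbinol centre is lost in step 9.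

Step 9
Reactants: 15 Baylis–Hillman alcohol
Product: 16 tert-butyl (2Z)-2-(bromomethyl)penta-2,4-dienoate
Conditions: PBr3, Et2O, −10 → 0 °C
Reagents that add atoms: phosphorus tribromide, BrP(Br)Br
Why: SN2' bromination of the Baylis–Hillman alcohol with allylic transposition gives the thermodynamically favoured conjugated (Z)-2-(bromomethyl)dienoate (CH2Br cis to the vinyl group).

Step 10
Reactants: 12 α-hydroxy aldehyde; 16 dienyl bromide
Product: 17 di-tert-butyl (3R,4S,5S,6E)-3-ethenyl-4,5-dihydroxy-2-methylidene-6-(4-methylidenehex-5-en-1-ylidene)heptanedioate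
Conditions: In powder, THF/H2O (1:1), 23 °C
Reagents that add atoms: none
Why: Indium-mediated Barbier allylation in water: the allylindium reacts at its γ-carbon through a chair transition state (Z-type reagent, hence C7/C8 syn) on the indium-chelated α-hydroxy aldehyde (Cram-chelate control, hence threo C8/C9), which sets C7 and C8; the tert-butyl ester prevents lactonisation onto O8.

Step 11
Reactants: 17 diol; 18 angelic acid
Product: 20 di-tert-butyl (3R,4S,5S,6E)-3-ethenyl-2-methylidene-6-(4-methylidenehex-5-en-1-ylidene)-4,5-bis{[(2Z)-2-methylbut-2-enoyl]oxy}heptanedioate, via mixed anhydride 19 (not isolated)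
Conditions: 18 (6 equiv), 2,4,6-Cl3C6H2COCl (6 equiv), Et3N (8 equiv), toluene, 23 °C, 2 h; then 17, 80 °C (no DMAP)
Reagents that add atoms: angelic acid (second equivalent), C/C=C(/C)C(=O)O
Why: Yamaguchi esterification in which two molecules of angelic acid, each activated as mixed anhydride 19, acylate the two secondary hydroxyls (C8–OH and C9–OH) of one molecule of 17 with retention at carbon; the excess of 19 drives the double acylation, and leaving out DMAP suppresses the angelate-to-tiglate isomerisation.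

Step 12
Reactants: 20 bis-angelate triene
Product: 21 tert-butyl (1E,6Z,8R,9S,10S)-8-[3-(tert-butoxy)-3-oxoprop-1-en-2-yl]-5-methylidene-9,10-bis{[(2Z)-2-methylbut-2-enoyl]oxy}cyclodeca-1,6-diene-1-carboxylate
Conditions: second-generation Hoveyda–Grubbs catalyst RuCl2(SIMes)(=CH-C6H4-2-Oi-Pr) (10 mol%), 1,4-benzoquinone (20 mol%), toluene (1 mM), 80 °C, argon sparge
Reagents that add atoms: none
Why: Ring-closing olefin metathesis joins the two monosubstituted vinyl groups (the 1,1-disubstituted and trisubstituted olefins are spectators), with the (E)-enoate turn and the vicinal diester pre-organising the chain; the ring-cis C5=C6 is expected, and either geometry converges in step 13.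

Step 13
Reactants: 21 macrocyclic diene
Product: 23 (3aS,4S,5S,6E,10Z,11aR)-10-methyl-3-methylidene-4,5-bis{[(2Z)-2-methylbut-2-enoyl]oxy}-2-oxo-2,3,3a,4,5,8,9,11a-octahydrocyclodeca[b]furan-6-carboxylic acid (CNP0154468.1), via lactone tert-butyl ester 22 (not isolated)
Conditions: Tf2NH (10 mol%), (CF3)2CHOH/CH2Cl2 (1:4), −20 → 20 °C
Reagents that add atoms: none
Why: Proposed new method: Brønsted-acid-catalysed 1,4-hydrolactonisation of a macrocyclic exocyclic 1,3-diene with a tert-butyl ester as latent carboxylate — Tf2NH protonates the terminal C15 methylene of the diene (the only electron-rich π-system, all other olefins being acrylate-type acceptors, so cation–olefin cyclisation is shut off) to give the C4–C5–C6 allyl cation, the C12 ester carbonyl oxygen closes the five-membered ring at C6 and loses isobutene (returning H+), and the same acid then cleaves the C14 tert-butyl ester; the ring holds the C7–C8 bond away from C5, so the C12 carbonyl oxygen is delivered to the C6 face anti to C8 and gives the trans-fused lactone (6R), while protonation of the s-trans diene leaves C3 cis to C6, the ring-cis 4Z olefin that is also the less strained geometry in a ten-membered ring; the closest known reaction types are acid-catalysed hydro-acyloxylation (hydrolactonisation) of alkenoic acids and 1,4-hydrofunctionalisation of 2-substituted 1,3-dienes, and it has not been shown on a macrocyclic diene to set a ring-fusion stereocentre and a ring-olefin geometry.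

## Compound list

1 | (4S)-4-benzyl-1,3-oxazolidin-2-one | O=C1N[C@@H](Cc2ccccc2)CO1 | starting material
2 | bromoacetyl bromide | BrCC(Br)=O | starting material
3 | (4S)-4-benzyl-3-(bromoacetyl)-1,3-oxazolidin-2-one | BrCC(=O)N1C(=O)OC[C@@H]1Cc1ccccc1 | intermediate
4 | tert-butyl (diethoxyphosphoryl)acetate | CCOP(=O)(OCC)CC(=O)OC(C)(C)C | starting material
5 | tert-butyl 4-[(4S)-4-benzyl-2-oxo-1,3-oxazolidin-3-yl]-2-(diethoxyphosphoryl)-4-oxobutanoate (both C2 epimers) | CCOP(=O)(OCC)C(CC(=O)N1C(=O)OC[C@@H]1Cc1ccccc1)C(=O)OC(C)(C)C | intermediate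
6 | myrcene (7-methyl-3-methylideneocta-1,6-diene) | C=CC(=C)CCC=C(C)C | starting material
7 | 3,3-dimethyl-5-(3-methylidenepent-4-en-1-yl)-1,2,4-trioxolane (ozonide) | C=CC(=C)CCC1OOC(C)(C)O1 | intermediate
8 | 4-methylidenehex-5-enal | C=CC(=C)CCC=O | intermediate
9 | tert-butyl (2E)-2-{2-[(4S)-4-benzyl-2-oxo-1,3-oxazolidin-3-yl]-2-oxoethyl}-6-methylideneocta-2,7-dienoate | C=CC(=C)CC/C=C(\CC(=O)N1C(=O)OC[C@@H]1Cc1ccccc1)C(=O)OC(C)(C)C | intermediate
10 | tert-butyl (2E)-2-{(1S)-2-[(4S)-4-benzyl-2-oxo-1,3-oxazolidin-3-yl]-1-hydroxy-2-oxoethyl}-6-methylideneocta-2,7-dienoate | C=CC(=C)CC/C=C(\[C@H](O)C(=O)N1C(=O)OC[C@@H]1Cc1ccccc1)C(=O)OC(C)(C)C | intermediate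
11 | tert-butyl (2E)-2-[(1S)-1,2-dihydroxyethyl]-6-methylideneocta-2,7-dienoate | C=CC(=C)CC/C=C(\[C@H](O)CO)C(=O)OC(C)(C)C | intermediate
12 | tert-butyl (2E)-2-[(1S)-1-hydroxy-2-oxoethyl]-6-methylideneocta-2,7-dienoate | C=CC(=C)CC/C=C(\[C@H](O)C=O)C(=O)OC(C)(C)C | intermediate
13 | tert-butyl acrylate | C=CC(=O)OC(C)(C)C | starting material
14 | acrolein | C=CC=O | starting material
15 | tert-butyl 3-hydroxy-2-methylidenepent-4-enoate (racemic) | C=CC(O)C(=C)C(=O)OC(C)(C)C | intermediate
16 | tert-butyl (2Z)-2-(bromomethyl)penta-2,4-dienoate | C=C/C=C(\CBr)C(=O)OC(C)(C)C | intermediate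
17 | di-tert-butyl (3R,4S,5S,6E)-3-ethenyl-4,5-dihydroxy-2-methylidene-6-(4-methylidenehex-5-en-1-ylidene)heptanedioate | C=CC(=C)CC/C=C(\[C@H](O)[C@@H](O)[C@H](C=C)C(=C)C(=O)OC(C)(C)C)C(=O)OC(C)(C)C | intermediate
18 | angelic acid, (2Z)-2-methylbut-2-enoic acid | C/C=C(/C)C(=O)O | starting material
19 | (2Z)-2-methylbut-2-enoic 2,4,6-trichlorobenzoic anhydride | C/C=C(/C)C(=O)OC(=O)c1c(Cl)cc(Cl)cc1Cl | intermediate
20 | di-tert-butyl (3R,4S,5S,6E)-3-ethenyl-2-methylidene-6-(4-methylidenehex-5-en-1-ylidene)-4,5-bis{[(2Z)-2-methylbut-2-enoyl]oxy}heptanedioate | C=CC(=C)CC/C=C(\[C@H](OC(=O)/C(C)=C\C)[C@@H](OC(=O)/C(C)=C\C)[C@H](C=C)C(=C)C(=O)OC(C)(C)C)C(=O)OC(C)(C)C | intermediate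
21 | tert-butyl (1E,6Z,8R,9S,10S)-8-[3-(tert-butoxy)-3-oxoprop-1-en-2-yl]-5-methylidene-9,10-bis{[(2Z)-2-methylbut-2-enoyl]oxy}cyclodeca-1,6-diene-1-carboxylate | C=C1CC/C=C(\[C@H](OC(=O)/C(C)=C\C)[C@@H](OC(=O)/C(C)=C\C)[C@H](/C=C\1)C(=C)C(=O)OC(C)(C)C)C(=O)OC(C)(C)C | intermediate
22 | tert-butyl (3aS,4S,5S,6E,10Z,11aR)-10-methyl-3-methylidene-4,5-bis{[(2Z)-2-methylbut-2-enoyl]oxy}-2-oxo-2,3,3a,4,5,8,9,11a-octahydrocyclodeca[b]furan-6-carboxylate | C=C1C(=O)O[C@@H]2/C=C(/C)CC/C=C(/C(=O)OC(C)(C)C)[C@H](OC(=O)/C(C)=C\C)[C@@H](OC(=O)/C(C)=C\C)[C@@H]12 | intermediate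
23 | (3aS,4S,5S,6E,10Z,11aR)-10-methyl-3-methylidene-4,5-bis{[(2Z)-2-methylbut-2-enoyl]oxy}-2-oxo-2,3,3a,4,5,8,9,11a-octahydrocyclodeca[b]furan-6-carboxylic acid | C=C1C(=O)O[C@@H]2/C=C(/C)CC/C=C(/C(=O)O)[C@H](OC(=O)/C(C)=C\C)[C@@H](OC(=O)/C(C)=C\C)[C@@H]12 | target

## Step count and risks

Total step count: 13. Longest linear sequence: 10 steps (1, 2, 4, 5, 6, 7, 10, 11, 12, 13).

The three steps most likely to fail:

**Step 13 (proposed new hydrolactonisation).** The allyl cation may be captured with the wrong ring fusion or olefin geometry, or the allylic lactone may re-ionise. The fallback uses known chemistry; it sets out from 21 and comes back at 23. Both tert-butyl esters are cleaved with TMSOTf/2,6-lutidine (CH2Cl2, 0 °C, aqueous work-up) to give the macrocyclic diene diacid F1. Treating it with I2 in MeCN at 0 °C without base (reversible, thermodynamically controlled 1,4-iodolactonisation, with iodine on the terminal C15 and carboxylate oxygen on C6, favouring the trans-fused lactone) gives the 15-iodo lactone F2. Reductive deiodination with Bu3SnH and Et3B/air in toluene at −78 °C, with hydrogen delivered to the primary end of the allyl radical, then gives 23.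

**Step 12 (ring-closing metathesis to a ten-membered carbocycle).** Oligomerisation or reaction at the 1,1-disubstituted olefins can win. The fallback sets out from 17 and comes back at 21; it cyclises a conformationally locked precursor before the bulky esters are in place and acylates on the macrocycle. Diol 17 is converted with 2,2-dimethoxypropane and PPTS into the trans-dioxolane acetonide triene F3, which is closed with RuCl2(SIMes)(=CH-C6H4-2-Oi-Pr) (10 mol%) in toluene (1 mM) at 80 °C to the macrocyclic acetonide F4. Aqueous 80% AcOH at 40 °C releases the macrocyclic diol F5, which is esterified with two equivalents of angelic acid 18 under the step 11 conditions to give 21.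

**Step 10 (indium Barbier on a non-isolated α-hydroxy aldehyde).** The aldehyde can epimerise or rearrange to the ketol, and the diastereoselectivity rests on chelation in water. The fallback sets out from 10 and comes back at 17; it uses an isolable, protected chelating aldehyde and a magnesium-chelate-controlled organozinc addition. Imide 10 is protected with 4-methoxybenzyl trichloroacetimidate and catalytic La(OTf)3 to give the PMB ether imide F6. LiBH4 reduction gives the PMB-protected primary alcohol F7, and Dess–Martin oxidation gives the α-PMB-oxy aldehyde F8. The organozinc bromide (R–ZnBr) made from 16 and Zn dust in THF is added at −78 °C to F8 precomplexed with MgBr2·OEt2 to give the PMB-protected adduct F9 (Cram-chelate and chair control, same C7/C8 sense). MgBr2·OEt2/Me2S in CH2Cl2 removes the PMB group to give 17.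

## Further compounds

F1 | step 13 | (1E,6Z,8R,9S,10S)-8-(1-carboxyethenyl)-5-methylidene-9,10-bis{[(2Z)-2-methylbut-2-enoyl]oxy}cyclodeca-1,6-diene-1-carboxylic acid | C=C1CC/C=C(\[C@H](OC(=O)/C(C)=C\C)[C@@H](OC(=O)/C(C)=C\C)[C@H](/C=C\1)C(=C)C(=O)O)C(=O)O
F2 | step 13 | 15-iodo derivative of 23 (iodomethyl in place of the ring methyl, same geometry and configurations) | C=C1C(=O)O[C@@H]2/C=C(/CI)CC/C=C(/C(=O)O)[C@H](OC(=O)/C(C)=C\C)[C@@H](OC(=O)/C(C)=C\C)[C@@H]12
F3 | step 12 | acetonide of 17, di-tert-butyl (3R,4S,5S,6E)-3-ethenyl-4,5-(isopropylidenedioxy)-2-methylidene-6-(4-methylidenehex-5-en-1-ylidene)heptanedioate | C=CC(=C)CC/C=C(\[C@@H]1OC(C)(C)O[C@H]1[C@H](C=C)C(=C)C(=O)OC(C)(C)C)C(=O)OC(C)(C)C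
F4 | step 12 | tert-butyl (1E,6Z,8R,9S,10S)-8-[3-(tert-butoxy)-3-oxoprop-1-en-2-yl]-9,10-(isopropylidenedioxy)-5-methylidenecyclodeca-1,6-diene-1-carboxylate | C=C1CC/C=C(\[C@@H]2OC(C)(C)O[C@H]2[C@H](/C=C\1)C(=C)C(=O)OC(C)(C)C)C(=O)OC(C)(C)C
F5 | step 12 | tert-butyl (1E,6Z,8R,9S,10S)-8-[3-(tert-butoxy)-3-oxoprop-1-en-2-yl]-9,10-dihydroxy-5-methylidenecyclodeca-1,6-diene-1-carboxylate | C=C1CC/C=C(\[C@H](O)[C@@H](O)[C@H](/C=C\1)C(=C)C(=O)OC(C)(C)C)C(=O)OC(C)(C)C
F6 | step 10 | tert-butyl (2E)-2-{(1S)-2-[(4S)-4-benzyl-2-oxo-1,3-oxazolidin-3-yl]-1-[(4-methoxybenzyl)oxy]-2-oxoethyl}-6-methylideneocta-2,7-dienoate | C=CC(=C)CC/C=C(\[C@H](OCc1ccc(OC)cc1)C(=O)N1C(=O)OC[C@@H]1Cc1ccccc1)C(=O)OC(C)(C)C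
F7 | step 10 | tert-butyl (2E)-2-{(1S)-2-hydroxy-1-[(4-methoxybenzyl)oxy]ethyl}-6-methylideneocta-2,7-dienoate | C=CC(=C)CC/C=C(\[C@H](OCc1ccc(OC)cc1)CO)C(=O)OC(C)(C)C
F8 | step 10 | tert-butyl (2E)-2-{(1S)-1-[(4-methoxybenzyl)oxy]-2-oxoethyl}-6-methylideneocta-2,7-dienoate | C=CC(=C)CC/C=C(\[C@H](OCc1ccc(OC)cc1)C=O)C(=O)OC(C)(C)C
F9 | step 10 | di-tert-butyl (3R,4S,5S,6E)-3-ethenyl-4-hydroxy-5-[(4-methoxybenzyl)oxy]-2-methylidene-6-(4-methylidenehex-5-en-1-ylidene)heptanedioate | C=CC(=C)CC/C=C(\[C@H](OCc1ccc(OC)cc1)[C@@H](O)[C@H](C=C)C(=C)C(=O)OC(C)(C)C)C(=O)OC(C)(C)C
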